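**Plan**

Numbering: ring A carries the C7–C9 chain, ring B the C7′–C9′ chain, and the two halves are linked through the C8–O–C4′ ether.
Retrosynthesis: after two acetonides and one benzyl ether are removed, the C1′–C7′ aryl–alkyl bond is cut first (ring B bromide plus a redox-active ester carrying the C8′/C9′ diol), then C1–C7 (aryl Grignard plus aldehyde), then the C8–O ether bond.
Enabling feature: C8′ lies beyond ring B, out of reach of any influence from C7/C8, and is held to ring B only by the C1′–C7′ bond to a CH2 that bears a 1,2-diol; a chiral-pool acid one carbon longer can therefore deliver C7′–C9′ by decarboxylation at C7′.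
Forward: a glycerate C3 unit is etherified with the ring B phenol (C8–O), ring A is added at C7, the 7,9-diol is tied up as an acetonide, and the C7′–C9′ unit is then joined at C1′; no ring of the skeleton is formed.
Stereochemistry: C8 (R) by Mitsunobu inversion of an (S)-glycerate; C7 (S) by Felkin–Anh addition under control of C8; C8′ (S) bought with (S)-4-(2-hydroxyethyl)-2,2-dimethyl-1,3-dioxolane.

Key step: step 11

Assumption: building blocks 1 and 12 are bought as single enantiomers; they are the acetonides derived from L-glyceric acid (L-serine series) and from L-malic acid.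

**Route**

Step 1
Reactants: 1 methyl (4S)-2,2-dimethyl-1,3-dioxolane-4-carboxylate
Product: 2 methyl (2S)-2,3-dihydroxypropanoate
Conditions: Amberlyst 15 (H+ form), MeOH, rt
Reagents that add atoms: none
Why: Acid-catalysed transketalisation to methanol frees the diol without touching the methyl ester or the α-stereocentre.

Step 2
Reactants: 2 methyl (2S)-2,3-dihydroxypropanoate
Product: 3 methyl (2S)-3-[(tert-butyldiphenylsilyl)oxy]-2-hydroxypropanoate
Conditions: TBDPSCl (1.05 equiv), imidazole, CH2Cl2, 0 °C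
Reagents that add atoms: tert-butyl(chloro)diphenylsilane, CC(C)(C)[Si](Cl)(c1ccccc1)c1ccccc1
Why: Silyl ether formation with a bulky chlorosilane should pick the primary hydroxyl over the hindered, less nucleophilic α-hydroxy ester OH.

Step 3
Reactants: 3 methyl (2S)-3-[(tert-butyldiphenylsilyl)oxy]-2-hydroxypropanoate; 4 4-bromo-2,6-dimethoxyphenol
Product: 5 methyl (2R)-2-(4-bromo-2,6-dimethoxyphenoxy)-3-[(tert-butyldiphenylsilyl)oxy]propanoate
Conditions: PPh3, DIAD, THF, 0 °C to rt
Reagents that add atoms: none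
Why: Mitsunobu etherification, in which the phenoxide displaces the oxyphosphonium of the α-hydroxy ester in an SN2 step with inversion, so (S) becomes (R) at the future C8.

Step 4
Reactants: 4 4-bromo-2,6-dimethoxyphenol
Product: 6 2-(benzyloxy)-5-bromo-1,3-dimethoxybenzene
Conditions: BnBr, K2CO3, DMF, rt
Reagents that add atoms: benzyl bromide, BrCc1ccccc1
Why: Williamson ether synthesis on a phenoxide, which masks the ring A phenol as a group that hydrogenolysis removes at the end.

Step 5
Reactants: 5 methyl (2R)-2-(4-bromo-2,6-dimethoxyphenoxy)-3-[(tert-butyldiphenylsilyl)oxy]propanoate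
Product: 7 (2R)-2-(4-bromo-2,6-dimethoxyphenoxy)-3-[(tert-butyldiphenylsilyl)oxy]propanal
Conditions: i-Bu2AlH (1.1 equiv), CH2Cl2, −78 °C; aq. potassium sodium tartrate; used at once
Reagents that add atoms: none
Why: Partial ester reduction with i-Bu2AlH at low temperature, where the α-alkoxy-stabilised aluminium hemiacetal holds until work-up; immediate use of the aldehyde should keep C8 from epimerising.

Step 6
Reactants: 7 (2R)-2-(4-bromo-2,6-dimethoxyphenoxy)-3-[(tert-butyldiphenylsilyl)oxy]propanal; 6 2-(benzyloxy)-5-bromo-1,3-dimethoxybenzene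
Product: 9 (1S,2R)-1-[4-(benzyloxy)-3,5-dimethoxyphenyl]-2-(4-bromo-2,6-dimethoxyphenoxy)-3-[(tert-butyldiphenylsilyl)oxy]propan-1-ol, via aryl Grignard reagent 8 (not isolated)
Conditions: 6 (1.5 equiv), Mg turnings, THF, reflux; then 7, THF, −78 to −40 °C; aq. NH4Cl
Reagents that add atoms: none
Why: Grignard addition under polar Felkin–Anh control, with the aryloxy group anti to the incoming aryl and attack past C8–H, should give the 7,8-anti (erythro) alcohol with C7 (S), since the weakly basic, hindered aryl ether and the bulky silyl ether are poor chelators in THF; the ring B bromide does not exchange with an aryl Grignard at this temperature.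

Step 7
Reactants: 9 (1S,2R)-1-[4-(benzyloxy)-3,5-dimethoxyphenyl]-2-(4-bromo-2,6-dimethoxyphenoxy)-3-[(tert-butyldiphenylsilyl)oxy]propan-1-ol
Product: 10 (1S,2R)-1-[4-(benzyloxy)-3,5-dimethoxyphenyl]-2-(4-bromo-2,6-dimethoxyphenoxy)propane-1,3-diol
Conditions: Bu4NF, AcOH, THF, 0 °C to rt
Reagents that add atoms: none
Why: Fluoride-driven cleavage of the silyl ether, buffered with acetic acid so that no free alkoxide acts on the aryloxy-bearing C8.

Step 8
Reactants: 10 (1S,2R)-1-[4-(benzyloxy)-3,5-dimethoxyphenyl]-2-(4-bromo-2,6-dimethoxyphenoxy)propane-1,3-diol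
Product: 11 (4S,5R)-4-[4-(benzyloxy)-3,5-dimethoxyphenyl]-5-(4-bromo-2,6-dimethoxyphenoxy)-2,2-dimethyl-1,3-dioxane
Conditions: Me2C(OMe)2, PPTS (cat.), CH2Cl2, rt
Reagents that add atoms: 2,2-dimethoxypropane, COC(C)(C)OC
Why: Acetonide formation by transacetalisation of the 1,3-diol, in which the anti diol closes to the trans-4,5-diequatorial dioxane and the mild acid should not ionise the benzylic C7–O bond.

Step 9
Reactants: 12 2-[(4S)-2,2-dimethyl-1,3-dioxolan-4-yl]ethanol
Product: 14 2-[(4S)-2,2-dimethyl-1,3-dioxolan-4-yl]acetic acid, via dioxolanyl acetaldehyde 13 (not isolated)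
Conditions: TEMPO (cat.), NaOCl (cat.), NaClO2, MeCN/NaH2PO4–Na2HPO4 buffer (pH 6.7), 35 °C
Reagents that add atoms: sodium chlorite, [Na+].[O-]Cl=O
Why: Oxoammonium oxidation to the aldehyde followed by Pinnick-type chlorite oxidation in one pot at buffered pH, which should spare the acetonide and leave the stereocentre untouched.

Step 10
Reactants: 14 2-[(4S)-2,2-dimethyl-1,3-dioxolan-4-yl]acetic acid
Product: 15 1,3-dioxoisoindolin-2-yl 2-[(4S)-2,2-dimethyl-1,3-dioxolan-4-yl]acetate
Conditions: N-hydroxyphthalimide, DIC, DMAP (cat.), CH2Cl2, rt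
Reagents that add atoms: N-hydroxyphthalimide, O=C1c2ccccc2C(=O)N1O
Why: Carbodiimide (Steglich-type) esterification under neutral conditions gives the redox-active ester without risk to the acetonide.

Step 11
Reactants: 11 (4S,5R)-4-[4-(benzyloxy)-3,5-dimethoxyphenyl]-5-(4-bromo-2,6-dimethoxyphenoxy)-2,2-dimethyl-1,3-dioxane; 15 1,3-dioxoisoindolin-2-yl 2-[(4S)-2,2-dimethyl-1,3-dioxolan-4-yl]acetate
Product: 16 (4S,5R)-4-[4-(benzyloxy)-3,5-dimethoxyphenyl]-5-(4-{[(4S)-2,2-dimethyl-1,3-dioxolan-4-yl]methyl}-2,6-dimethoxyphenoxy)-2,2-dimethyl-1,3-dioxane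
Conditions: 15 (2 equiv), NiCl2·6H2O (20 mol%), 2,2′-bipyridine (20 mol%), AgNO3 (0.3 equiv), Mg anode, reticulated vitreous carbon cathode, NMP, constant current, rt
Reagents that add atoms: none
Why: Cathodic reduction of the bipyridine-ligated divalent nickel salt gives low-valent nickel, which inserts into the C1′–Br bond of 11, while one-electron reduction of 15 expels phthalimide anion and CO2 to leave the primary C7′ radical; capture of that radical at the aryl–nickel centre and reductive elimination from the resulting trivalent aryl(alkyl)nickel species form the C1′–C7′ bond, with the magnesium anode supplying the electrons. The closest known reaction type is the nickel-electrocatalytic decarboxylative arylation of N-hydroxyphthalimide esters with aryl halides, which is established for primary alkyl esters and aryl bromides. No ring closes and no stereocentre is created: the radical sits on C7′, next to but not on C8′, so the (S) centre bought with 12 is carried over unchanged, and C7/C8 are locked in the dioxane far from the reacting site. The selectivity required is cross-coupling over biaryl formation, hydrodebromination and dimerisation or reduction of the alkyl radical; it should be secured by the bipyridine ligand, the silver-coated cathode and low current that release the radical slowly, the excess of 15, and the fact that C1′–Br is the only carbon–halogen bond and is flanked by the unsubstituted C2′ and C6′ positions. Loss of a β-alkoxide from the alkyl–nickel stage is disfavoured because the β-oxygen is tied into the dioxolane acetal, and every hydroxyl is masked.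

Step 12
Reactants: 16 (4S,5R)-4-[4-(benzyloxy)-3,5-dimethoxyphenyl]-5-(4-{[(4S)-2,2-dimethyl-1,3-dioxolan-4-yl]methyl}-2,6-dimethoxyphenoxy)-2,2-dimethyl-1,3-dioxane
Product: 17 (1S,2R)-1-[4-(benzyloxy)-3,5-dimethoxyphenyl]-2-{4-[(2S)-2,3-dihydroxypropyl]-2,6-dimethoxyphenoxy}propane-1,3-diol
Conditions: AcOH/H2O (4:1), 40 °C
Reagents that add atoms: none
Why: Acid-catalysed hydrolysis of both isopropylidene acetals in one pot, under acid weak enough that the benzylic C7–O bond of the still benzyl-protected ring A should not ionise and scramble C7.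

Step 13
Reactants: 17 (1S,2R)-1-[4-(benzyloxy)-3,5-dimethoxyphenyl]-2-{4-[(2S)-2,3-dihydroxypropyl]-2,6-dimethoxyphenoxy}propane-1,3-diol
Product: 18 (1S,2R)-2-{4-[(2S)-2,3-dihydroxypropyl]-2,6-dimethoxyphenoxy}-1-(4-hydroxy-3,5-dimethoxyphenyl)propane-1,3-diol
Conditions: H2 (1 atm), 10% Pd/C, EtOAc/MeOH, rt
Reagents that add atoms: none
Why: Hydrogenolysis of the benzyl aryl ether on palladium under neutral conditions, which should leave the secondary benzylic alcohol and the alkyl aryl ether intact.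

**Compound list**

1 | methyl (4S)-2,2-dimethyl-1,3-dioxolane-4-carboxylate | COC(=O)[C@@H]1COC(C)(C)O1 | starting material
2 | methyl (2S)-2,3-dihydroxypropanoate | COC(=O)[C@@H](O)CO | intermediate
3 | methyl (2S)-3-[(tert-butyldiphenylsilyl)oxy]-2-hydroxypropanoate | COC(=O)[C@@H](O)CO[Si](c1ccccc1)(c1ccccc1)C(C)(C)C | intermediate
4 | 4-bromo-2,6-dimethoxyphenol | COc1cc(Br)cc(OC)c1O | starting material
5 | methyl (2R)-2-(4-bromo-2,6-dimethoxyphenoxy)-3-[(tert-butyldiphenylsilyl)oxy]propanoate | COC(=O)[C@H](Oc1c(OC)cc(Br)cc1OC)CO[Si](c1ccccc1)(c1ccccc1)C(C)(C)C | intermediate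
6 | 2-(benzyloxy)-5-bromo-1,3-dimethoxybenzene | COc1cc(Br)cc(OC)c1OCc1ccccc1 | intermediate
7 | (2R)-2-(4-bromo-2,6-dimethoxyphenoxy)-3-[(tert-butyldiphenylsilyl)oxy]propanal | O=C[C@H](Oc1c(OC)cc(Br)cc1OC)CO[Si](c1ccccc1)(c1ccccc1)C(C)(C)C | intermediate
8 | [4-(benzyloxy)-3,5-dimethoxyphenyl]magnesium bromide | COc1cc([Mg]Br)cc(OC)c1OCc1ccccc1 | intermediate
9 | (1S,2R)-1-[4-(benzyloxy)-3,5-dimethoxyphenyl]-2-(4-bromo-2,6-dimethoxyphenoxy)-3-[(tert-butyldiphenylsilyl)oxy]propan-1-ol | COc1cc([C@H](O)[C@@H](CO[Si](c2ccccc2)(c2ccccc2)C(C)(C)C)Oc2c(OC)cc(Br)cc2OC)cc(OC)c1OCc1ccccc1 | intermediate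
10 | (1S,2R)-1-[4-(benzyloxy)-3,5-dimethoxyphenyl]-2-(4-bromo-2,6-dimethoxyphenoxy)propane-1,3-diol | COc1cc([C@H](O)[C@@H](CO)Oc2c(OC)cc(Br)cc2OC)cc(OC)c1OCc1ccccc1 | intermediate
11 | (4S,5R)-4-[4-(benzyloxy)-3,5-dimethoxyphenyl]-5-(4-bromo-2,6-dimethoxyphenoxy)-2,2-dimethyl-1,3-dioxane | CC1(C)OC[C@@H](Oc2c(OC)cc(Br)cc2OC)[C@H](c2cc(OC)c(OCc3ccccc3)c(OC)c2)O1 | intermediate
12 | 2-[(4S)-2,2-dimethyl-1,3-dioxolan-4-yl]ethanol | CC1(C)OC[C@H](CCO)O1 | starting material
13 | 2-[(4S)-2,2-dimethyl-1,3-dioxolan-4-yl]acetaldehyde | CC1(C)OC[C@H](CC=O)O1 | intermediate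
14 | 2-[(4S)-2,2-dimethyl-1,3-dioxolan-4-yl]acetic acid | CC1(C)OC[C@H](CC(=O)O)O1 | intermediate
15 | 1,3-dioxoisoindolin-2-yl 2-[(4S)-2,2-dimethyl-1,3-dioxolan-4-yl]acetate | O=C(C[C@H]1COC(C)(C)O1)ON1C(=O)c2ccccc2C1=O | intermediate
16 | (4S,5R)-4-[4-(benzyloxy)-3,5-dimethoxyphenyl]-5-(4-{[(4S)-2,2-dimethyl-1,3-dioxolan-4-yl]methyl}-2,6-dimethoxyphenoxy)-2,2-dimethyl-1,3-dioxane | CC1(C)OC[C@@H](Oc2c(OC)cc(C[C@H]3COC(C)(C)O3)cc2OC)[C@H](c2cc(OC)c(OCc3ccccc3)c(OC)c2)O1 | intermediate
17 | (1S,2R)-1-[4-(benzyloxy)-3,5-dimethoxyphenyl]-2-{4-[(2S)-2,3-dihydroxypropyl]-2,6-dimethoxyphenoxy}propane-1,3-diol | COc1cc([C@H](O)[C@@H](CO)Oc2c(OC)cc(C[C@H](O)CO)cc2OC)cc(OC)c1OCc1ccccc1 | intermediate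
18 | (1S,2R)-2-{4-[(2S)-2,3-dihydroxypropyl]-2,6-dimethoxyphenoxy}-1-(4-hydroxy-3,5-dimethoxyphenyl)propane-1,3-diol (CNP0229130.1) | COc1cc([C@H](O)[C@@H](CO)Oc2c(OC)cc(C[C@H](O)CO)cc2OC)cc(OC)c1O | target

**Step count**

Total: 13 steps.
Longest linear sequence: 10 steps (steps 1, 2, 3, 5, 6, 7, 8, 11, 12, 13).

**Steps most likely to fail**

Step 11. Oxidative addition of nickel into the electron-rich C1′–Br bond may be slow, so that hydrodebromination of the aryl partner and dimerisation or reduction of the alkyl radical outrun the cross-coupling. The fallback sets out from 11 and comes back at 18. Bromine–lithium exchange on 11 (n-BuLi, THF, −78 °C) is followed by BF3·OEt2-assisted opening of (S)-benzyl glycidyl ether (C1O[C@@H]1COCc1ccccc1) at its CH2 terminus. This should give (2S)-1-(benzyloxy)-3-(4-{[(4S,5R)-4-[4-(benzyloxy)-3,5-dimethoxyphenyl]-2,2-dimethyl-1,3-dioxan-5-yl]oxy}-3,5-dimethoxyphenyl)propan-2-ol F1, in which C8′ comes from the epoxide and the same C1′–C7′ bond is formed by a polar route. Hydrolysis of the acetonide (AcOH/H2O, 40 °C) should give (1S,2R)-1-[4-(benzyloxy)-3,5-dimethoxyphenyl]-2-{4-[(2S)-3-(benzyloxy)-2-hydroxypropyl]-2,6-dimethoxyphenoxy}propane-1,3-diol F2, and hydrogenolysis of both benzyl ethers (H2, 10% Pd/C) then leads to 18.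

Step 6. Chelation by magnesium may compete with the Felkin–Anh pathway and erode the anti selectivity, and enolisation of the α-aryloxy aldehyde may erode the configuration at C8. The fallback sets out from 5 and comes back at 9, and sets C7 by hydride delivery instead of aryl delivery. Ester 5 is converted with MeNHOMe·HCl and AlMe3 (CH2Cl2, 0 °C) into (2R)-2-(4-bromo-2,6-dimethoxyphenoxy)-3-[(tert-butyldiphenylsilyl)oxy]-N-methoxy-N-methylpropanamide F3. Addition of Grignard reagent 8 (THF, −20 °C; Weinreb ketone synthesis) should give (2R)-1-[4-(benzyloxy)-3,5-dimethoxyphenyl]-2-(4-bromo-2,6-dimethoxyphenoxy)-3-[(tert-butyldiphenylsilyl)oxy]propan-1-one F4, which is kept cold and reduced at once. Chelation-controlled reduction with Zn(BH4)2 (Et2O, −78 °C), with hydride entering the zinc chelate of the ketone and the α-aryloxy oxygen from the side of C8–H, should give the anti alcohol 9.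

Step 3. The di-ortho-substituted phenol may be a sluggish Mitsunobu partner, leaving the oxyphosphonium intermediate time to eliminate towards the 3-silyloxyacrylate. The fallback sets out from 3 and comes back at 5. Alcohol 3 is converted with Tf2O and 2,6-lutidine (CH2Cl2, −78 °C) into methyl (2S)-3-[(tert-butyldiphenylsilyl)oxy]-2-{[(trifluoromethyl)sulfonyl]oxy}propanoate F5. Displacement of the triflate by the potassium salt of 4 (K2CO3, MeCN, 0 °C) is a classical SN2 reaction with inversion and should give 5.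

**Further compounds**

F1 | step 11 | (2S)-1-(benzyloxy)-3-(4-{[(4S,5R)-4-[4-(benzyloxy)-3,5-dimethoxyphenyl]-2,2-dimethyl-1,3-dioxan-5-yl]oxy}-3,5-dimethoxyphenyl)propan-2-ol | CC1(C)OC[C@@H](Oc2c(OC)cc(C[C@H](O)COCc3ccccc3)cc2OC)[C@H](c2cc(OC)c(OCc3ccccc3)c(OC)c2)O1
F2 | step 11 | (1S,2R)-1-[4-(benzyloxy)-3,5-dimethoxyphenyl]-2-{4-[(2S)-3-(benzyloxy)-2-hydroxypropyl]-2,6-dimethoxyphenoxy}propane-1,3-diol | COc1cc([C@H](O)[C@@H](CO)Oc2c(OC)cc(C[C@H](O)COCc3ccccc3)cc2OC)cc(OC)c1OCc1ccccc1
F3 | step 6 | (2R)-2-(4-bromo-2,6-dimethoxyphenoxy)-3-[(tert-butyldiphenylsilyl)oxy]-N-methoxy-N-methylpropanamide | CON(C)C(=O)[C@H](Oc1c(OC)cc(Br)cc1OC)CO[Si](c1ccccc1)(c1ccccc1)C(C)(C)C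
F4 | step 6 | (2R)-1-[4-(benzyloxy)-3,5-dimethoxyphenyl]-2-(4-bromo-2,6-dimethoxyphenoxy)-3-[(tert-butyldiphenylsilyl)oxy]propan-1-one | COc1cc(C(=O)[C@H](Oc2c(OC)cc(Br)cc2OC)CO[Si](c2ccccc2)(c2ccccc2)C(C)(C)C)cc(OC)c1OCc1ccccc1
F5 | step 3 | methyl (2S)-3-[(tert-butyldiphenylsilyl)oxy]-2-{[(trifluoromethyl)sulfonyl]oxy}propanoate | COC(=O)[C@@H](OS(=O)(=O)C(F)(F)F)CO[Si](c1ccccc1)(c1ccccc1)C(C)(C)C
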